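The ten-membered ring is not closed end to end. Its C1 ketone, C2 methylene, C3 carbinol and Z C4=C5 alkene form a γ,δ-unsaturated β-oxy ketone, the signature of a Claisen shift, so C2–C3 is disconnected and an oxygen is put between C1 and C5. The precursor 33 is thus an eight-membered 2-methyleneoxocane carrying an (E)-2-(4-methoxybenzyloxy)-1-methylvinyl group on C5 and the fully substituted C6–C10 chain. One thermal [3,3] shift forms C2–C3, enlarges the ring to the carbocycle, fixes the alkene geometry and relays the C5 configuration to C3. The 6,12-lactone and the C8 ester follow.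

Key step: step 19

Remark: locants C1–C15 are those of the germacrane skeleton of 41 (C1 ketone, C3 and C10 carbinols, C4=C5, C6–O–C12 lactone, C8 ester, C11=C13); TBS = tert-butyldimethylsilyl, TES = triethylsilyl, PMB = 4-methoxybenzyl.
Assumption: in step 7 (−)-Ipc2BOTf is taken to give the 6S,7S adduct; should its sense of induction on this enolate be the opposite, the enantiomeric reagent is used and nothing else changes.

Step 1
Reactants: 1 (R)-citramalic acid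
Product: 2 2-[(4R)-2,2,4-trimethyl-5-oxo-1,3-dioxolan-4-yl]acetic acid
Conditions: Me2C(OMe)2, TsOH·H2O (cat.), rt
Reagents that add atoms: 2,2-dimethoxypropane, COC(C)(C)OC
Why: Acid-catalysed acetal exchange ties the tertiary hydroxyl and its neighbouring carboxyl into a five-membered dioxolanone (favoured over the six-membered alternative), leaving only the C8 carboxyl free and the C10 centre untouched.

Step 2
Reactants: 3 ethyl 2-(bromomethyl)acrylate
Product: 4 2-(bromomethyl)prop-2-en-1-ol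
Conditions: i-Bu2AlH (2.2 equiv), CH2Cl2, −78 °C; Rochelle salt
Reagents that add atoms: none
Why: 1,2-Reduction of the acrylate ester by the aluminium hydride at low temperature should give the allylic alcohol while the allylic bromide survives.

Step 3
Reactants: 4 2-(bromomethyl)prop-2-en-1-ol
Product: 5 {[2-(bromomethyl)prop-2-en-1-yl]oxy}(tert-butyl)dimethylsilane
Conditions: TBSCl, Et3N, DMAP (cat.), CH2Cl2, 0 °C
Reagents that add atoms: tert-butyldimethylsilyl chloride, CC(C)(C)[Si](C)(C)Cl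
Why: DMAP-catalysed silylation of the primary alcohol is fast at 0 °C, so N-alkylation of the amine by the allylic bromide should not compete.

Step 4
Reactants: 2 2-[(4R)-2,2,4-trimethyl-5-oxo-1,3-dioxolan-4-yl]acetic acid; 5 {[2-(bromomethyl)prop-2-en-1-yl]oxy}(tert-butyl)dimethylsilane
Product: 8 (5R)-5-{2-oxo-4-[(TBS-oxy)methyl]pent-4-en-1-yl}-2,2,5-trimethyl-1,3-dioxolan-4-one, via acid chloride 6 (not isolated), via allylzinc bromide 7 (not isolated)
Conditions: 2, (COCl)2, DMF (cat.), CH2Cl2, 0 °C → rt, evaporate; 5, Zn, LiCl, THF, rt; then 7 (1.05 equiv) added to 6, THF, −78 °C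
Reagents that add atoms: none
Why: Acylation of an allylic zinc reagent by an acid chloride at −78 °C should stop at the β,γ-unsaturated ketone, because the acid chloride is far more electrophilic than the product ketone or the dioxolanone, and the symmetrical allyl unit makes the site of attack irrelevant.

Step 5
Reactants: 9 4-methoxybenzyl alcohol
Product: 10 allyl 4-methoxybenzyl ether
Conditions: NaH, allyl bromide, Bu4NI (cat.), THF, 0 °C → rt
Reagents that add atoms: allyl bromide, C=CCBr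
Why: Williamson ether synthesis of a primary alkoxide with an allylic halide.

Step 6
Reactants: 10 allyl 4-methoxybenzyl ether
Product: 11 2-[(4-methoxybenzyl)oxy]acetaldehyde
Conditions: OsO4 (cat.), NaIO4, 2,6-lutidine, dioxane/H2O, rt
Reagents that add atoms: osmium tetroxide, O=[Os](=O)(=O)=O (source of the carbonyl oxygen, regenerated by sodium periodate, [Na+].[O-]I(=O)(=O)=O)
Why: Lemieux–Johnson cleavage (dihydroxylation, then glycol scission) of the terminal alkene; the PMB ether is inert and the aldehyde is used fresh.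

Step 7
Reactants: 8 (5R)-5-{2-oxo-4-[(TBS-oxy)methyl]pent-4-en-1-yl}-2,2,5-trimethyl-1,3-dioxolan-4-one; 11 2-[(4-methoxybenzyl)oxy]acetaldehyde
Product: 13 (5R)-5-[(3S,4S)-4-hydroxy-5-(PMB-oxy)-2-oxo-3-[3-(TBS-oxy)prop-1-en-2-yl]pentyl]-2,2,5-trimethyl-1,3-dioxolan-4-one, via Z-enol borinate 12 (not isolated)
Conditions: (−)-Ipc2BOTf, i-Pr2NEt, CH2Cl2, −78 °C; 11, −78 → −20 °C; H2O2, MeOH/pH 7 buffer, 0 °C
Reagents that add atoms: none
Why: Reagent-controlled boron aldol reaction: enolization on the more acidic allylic C7 side gives the Z-enol borinate, whose closed chair transition state sets the 6,7-syn relationship while the isopinocampheyl ligands select the aldehyde face (6S,7S); the minor syn isomer is a diastereomer (C10 is already fixed) and should be separable.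

Step 8
Reactants: 13 (5R)-5-[(3S,4S)-4-hydroxy-5-(PMB-oxy)-2-oxo-3-[3-(TBS-oxy)prop-1-en-2-yl]pentyl]-2,2,5-trimethyl-1,3-dioxolan-4-one
Product: 15 (3R,5R)-3-hydroxy-5-[(2S,3S)-2-hydroxy-4-methylidene-1-(PMB-oxy)-5-(TBS-oxy)pentan-3-yl]-3-methyloxolan-2-one, via anti-diol 14 (not isolated)
Conditions: Me4NBH(OAc)3, MeCN/AcOH (1:1), −30 °C; work-up; PPTS (cat.), CH2Cl2, rt
Reagents that add atoms: none
Why: Evans–Saksena reduction: the C6 hydroxyl binds boron and delivers hydride intramolecularly through a chair, setting 8R (1,3-anti to O6); the new C8 hydroxyl then transacylates the activated dioxolanone (5-exo) to the γ-lactone with loss of acetone, which distinguishes O8 from O6.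

Step 9
Reactants: 15 (3R,5R)-3-hydroxy-5-[(2S,3S)-2-hydroxy-4-methylidene-1-(PMB-oxy)-5-(TBS-oxy)pentan-3-yl]-3-methyloxolan-2-one
Product: 16 (3R,5R)-3-hydroxy-3-methyl-5-[(2S,3R)-4-methylidene-1-(PMB-oxy)-2,5-bis(TBS-oxy)pentan-3-yl]oxolan-2-one
Conditions: TBSCl, imidazole, DMAP (cat.), DMF, 35 °C
Reagents that add atoms: tert-butyldimethylsilyl chloride, CC(C)(C)[Si](C)(C)Cl
Why: Silyl chloride/imidazole silylation is selective for the secondary C6 hydroxyl; the tertiary C10 hydroxyl next to the lactone carbonyl should not react under these conditions.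

Step 10
Reactants: 16 (3R,5R)-3-hydroxy-3-methyl-5-[(2S,3R)-4-methylidene-1-(PMB-oxy)-2,5-bis(TBS-oxy)pentan-3-yl]oxolan-2-one
Product: 19 (2R,4R,5R,6S)-2-methyl-7-(PMB-oxy)-6-(TBS-oxy)-5-[3-(TBS-oxy)prop-1-en-2-yl]-2,4-bis(TES-oxy)heptanoic acid, via lithium carboxylate 17 (not isolated), via tris(triethylsilyl) derivative 18 (not isolated)
Conditions: LiOH, THF/H2O, 0 °C → rt, evaporate to dryness; TESOTf, 2,6-lutidine, CH2Cl2, 0 °C → rt; K2CO3 (cat.), MeOH/H2O, 0 °C; pH 5 buffer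
Reagents that add atoms: lithium hydroxide, [Li+].[OH-]; triethylsilyl trifluoromethanesulfonate, CC[Si](CC)(CC)OS(=O)(=O)C(F)(F)F
Why: Saponification opens the lactone; silylating the carboxylate salt directly prevents re-lactonization and caps O8, the tertiary O10 and the carboxylate, and mild methanolysis then cleaves only the labile silyl ester.

Step 11
Reactants: 19 (2R,4R,5R,6S)-2-methyl-7-(PMB-oxy)-6-(TBS-oxy)-5-[3-(TBS-oxy)prop-1-en-2-yl]-2,4-bis(TES-oxy)heptanoic acid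
Product: 20 prop-2-en-1-yl (2R,4R,5R,6S)-2-methyl-7-(PMB-oxy)-6-(TBS-oxy)-5-[3-(TBS-oxy)prop-1-en-2-yl]-2,4-bis(TES-oxy)heptanoate
Conditions: allyl bromide, K2CO3, DMF, 0 °C → rt
Reagents that add atoms: allyl bromide, C=CCBr
Why: O-Alkylation of the carboxylate (SN2 on allyl bromide) masks C1 as an ester that is inert to the organozinc step and removable later under neutral conditions.

Step 12
Reactants: 20 prop-2-en-1-yl (2R,4R,5R,6S)-2-methyl-7-(PMB-oxy)-6-(TBS-oxy)-5-[3-(TBS-oxy)prop-1-en-2-yl]-2,4-bis(TES-oxy)heptanoate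
Product: 21 prop-2-en-1-yl (2R,4R,5R,6S)-7-hydroxy-2-methyl-6-(TBS-oxy)-5-[3-(TBS-oxy)prop-1-en-2-yl]-2,4-bis(TES-oxy)heptanoate
Conditions: DDQ, CH2Cl2/pH 7 buffer (10:1), 0 °C
Reagents that add atoms: none
Why: Oxidative PMB cleavage by DDQ under buffered conditions should leave the silyl ethers, the allyl ester and the 1,1-disubstituted alkene intact.

Step 13
Reactants: 21 prop-2-en-1-yl (2R,4R,5R,6S)-7-hydroxy-2-methyl-6-(TBS-oxy)-5-[3-(TBS-oxy)prop-1-en-2-yl]-2,4-bis(TES-oxy)heptanoate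
Product: 22 prop-2-en-1-yl (2R,4R,5R,6S)-2-methyl-7-oxo-6-(TBS-oxy)-5-[3-(TBS-oxy)prop-1-en-2-yl]-2,4-bis(TES-oxy)heptanoate
Conditions: Dess–Martin periodinane, NaHCO3, CH2Cl2, 0 °C → rt
Reagents that add atoms: none
Why: Dess–Martin oxidation under buffered, non-basic conditions should give the α-silyloxy aldehyde without epimerization at C6; it is used at once.

Step 14
Reactants: 9 4-methoxybenzyl alcohol; 23 trichloroethylene
Product: 26 1-methoxy-4-[(prop-1-yn-1-yloxy)methyl]benzene, via dichlorovinyl ether 24 (not isolated), via lithium alkynyl ether 25 (not isolated)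
Conditions: KH, THF, 0 °C; Cl2C=CHCl, −50 °C → rt; n-BuLi (2.5 equiv), −78 → −40 °C; MeI, DMPU, −78 → −20 °C; kept below 0 °C
Reagents that add atoms: iodomethane, CI
Why: Dichlorovinyl ether route to alkynyl ethers: the alkoxide adds to dichloroacetylene formed in situ, butyllithium effects elimination and chlorine–lithium exchange, and the lithium alkynyl ether is C-methylated; the product is kept cold because benzyl-type alkynyl ethers rearrange on warming.

Step 15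
Reactants: 22 prop-2-en-1-yl (2R,4R,5R,6S)-2-methyl-7-oxo-6-(TBS-oxy)-5-[3-(TBS-oxy)prop-1-en-2-yl]-2,4-bis(TES-oxy)heptanoate; 26 1-methoxy-4-[(prop-1-yn-1-yloxy)methyl]benzene
Product: 29 prop-2-en-1-yl (2R,4R,5R,6S,7R,8E)-7-hydroxy-2,8-dimethyl-9-(PMB-oxy)-6-(TBS-oxy)-5-[3-(TBS-oxy)prop-1-en-2-yl]-2,4-bis(TES-oxy)non-8-enoate, via alkenylzirconocene chloride 27 (not isolated), via alkenyl(methyl)zinc 28 (not isolated)
Conditions: 26 (1.6 equiv), Cp2Zr(H)Cl, CH2Cl2, 0 °C → rt; Me2Zn, toluene, −65 °C; 22, −65 → 0 °C; aq. NH4Cl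
Reagents that add atoms: none
Why: Hydrozirconation places the metal on the carbon β to oxygen by syn addition (E-alkenyl metal), zinc transmetalation gives a nucleophile that adds to the aldehyde but not to the ester, and Felkin–Anh attack anti to the C6 silyloxy group should give the 5,6-anti (5R) alcohol.

Step 16
Reactants: 29 prop-2-en-1-yl (2R,4R,5R,6S,7R,8E)-7-hydroxy-2,8-dimethyl-9-(PMB-oxy)-6-(TBS-oxy)-5-[3-(TBS-oxy)prop-1-en-2-yl]-2,4-bis(TES-oxy)non-8-enoate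
Product: 30 (2R,4R,5R,6S,7R,8E)-7-hydroxy-2,8-dimethyl-9-(PMB-oxy)-6-(TBS-oxy)-5-[3-(TBS-oxy)prop-1-en-2-yl]-2,4-bis(TES-oxy)non-8-enoic acid
Conditions: Pd(PPh3)4 (5 mol %), morpholine, THF, rt; carried on as the ammonium salt
Reagents that add atoms: none
Why: Tsuji–Trost deallylation: the palladium catalyst ionizes the allyl ester and morpholine traps the allyl fragment, so the carboxylate is freed under neutral conditions that the acid-labile enol ether and the silyl ethers tolerate.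

Step 17
Reactants: 30 (2R,4R,5R,6S,7R,8E)-7-hydroxy-2,8-dimethyl-9-(PMB-oxy)-6-(TBS-oxy)-5-[3-(TBS-oxy)prop-1-en-2-yl]-2,4-bis(TES-oxy)non-8-enoic acid
Product: 32 (3R,5R,6R,7S,8R)-3-methyl-8-[(1E)-1-(PMB-oxy)prop-1-en-2-yl]-7-(TBS-oxy)-6-[3-(TBS-oxy)prop-1-en-2-yl]-3,5-bis(TES-oxy)oxocan-2-one, via mixed anhydride 31 (not isolated)
Conditions: MNBA, DMAP, Et3N, CH2Cl2 (1 mM), rt, syringe pump
Reagents that add atoms: none
Why: Shiina macrolactonization: the acid is activated as the mixed anhydride with 2-methyl-6-nitrobenzoic acid and acylates the C5 hydroxyl under DMAP catalysis at room temperature; high dilution and the folded, heavily branched chain (quaternary C10, branched C6–C8) should favour eight-membered closure over oligomerization.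

Step 18
Reactants: 32 (3R,5R,6R,7S,8R)-3-methyl-8-[(1E)-1-(PMB-oxy)prop-1-en-2-yl]-7-(TBS-oxy)-6-[3-(TBS-oxy)prop-1-en-2-yl]-3,5-bis(TES-oxy)oxocan-2-one
Product: 33 (3R,5R,6R,7S,8R)-3-methyl-2-methylidene-8-[(1E)-1-(PMB-oxy)prop-1-en-2-yl]-7-(TBS-oxy)-6-[3-(TBS-oxy)prop-1-en-2-yl]-3,5-bis(TES-oxy)oxocane
Conditions: Cp2TiMe2 (3 equiv), toluene, 65 °C, dark; filtration through basic Al2O3
Reagents that add atoms: dimethyltitanocene, C[Ti](C)(C1C=CC=C1)C1C=CC=C1
Why: Petasis methylenation: titanocene methylidene formed on warming converts the lactone carbonyl (the only carbonyl present) into the exocyclic enol ether via an oxatitanacyclobutane, under non-acidic conditions that spare silyl ethers, the enol ether and the alkenes.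

Step 19
Reactants: 33 (3R,5R,6R,7S,8R)-3-methyl-2-methylidene-8-[(1E)-1-(PMB-oxy)prop-1-en-2-yl]-7-(TBS-oxy)-6-[3-(TBS-oxy)prop-1-en-2-yl]-3,5-bis(TES-oxy)oxocane
Product: 34 (3R,4Z,6R,7R,8R,10R)-4,10-dimethyl-3-(PMB-oxy)-6-(TBS-oxy)-7-[3-(TBS-oxy)prop-1-en-2-yl]-8,10-bis(TES-oxy)cyclodec-4-en-1-one
Conditions: toluene (degassed), Et3N (1%), sealed tube, 125 °C, base-washed glass
Reagents that add atoms: none
Why: Thermal, concerted [3,3]-sigmatropic (Claisen) shift of the allyl vinyl ether C2=C1–O–C5–C4=C3 through a chair, in which the C2–C3 bond forms suprafacially while O–C5 breaks, leaving the C1 ketone and the C4=C5 alkene. The closest known reaction type is the Claisen ring expansion of 2-methylene-6-alkenyltetrahydropyrans to cyclooct-4-enones, applied here to a ring two atoms larger. The ten-membered carbocycle (C1–C10) is closed by two-atom enlargement of the oxocane, C2 and C3 being inserted between C1 and C4, so no high dilution is needed. The only new stereocentre, C3, is controlled by C5 (R): the five-carbon C6–C10 strap should span C1 and C5 only with C6 axial on the chair, and the E enol ether keeps the C3 alkoxy group equatorial, which fixes the face of C3 that bonds to C2 (3R). The same axial C6 ends up cis to C3 across the new double bond, so the 4Z alkene is expected. The step needs chair over boat and [3,3] over heterolysis or [1,3] shift: the terminal alkoxy donor lowers the barrier so that about 125 °C should suffice, amine-buffered base-washed glassware suppresses acid-triggered ionization, and the quaternary C10 rules out migration of the exocyclic double bond into the ring.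

Step 20
Reactants: 34 (3R,4Z,6R,7R,8R,10R)-4,10-dimethyl-3-(PMB-oxy)-6-(TBS-oxy)-7-[3-(TBS-oxy)prop-1-en-2-yl]-8,10-bis(TES-oxy)cyclodec-4-en-1-one
Product: 35 (3R,4Z,6R,7R,8R,10R)-8-hydroxy-4,10-dimethyl-3-(PMB-oxy)-6-(TBS-oxy)-7-[3-(TBS-oxy)prop-1-en-2-yl]-10-(TES-oxy)cyclodec-4-en-1-one
Conditions: HF·pyridine, pyridine, THF, 0 °C, monitored
Reagents that add atoms: none
Why: Buffered fluoride desilylation discriminates by silyl size and steric access, so only the secondary C8 triethylsilyl ether should be cleaved; the tertiary C10 triethylsilyl ether and both TBS ethers stay, which is all the acylation requires.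

Step 21
Reactants: 35 (3R,4Z,6R,7R,8R,10R)-8-hydroxy-4,10-dimethyl-3-(PMB-oxy)-6-(TBS-oxy)-7-[3-(TBS-oxy)prop-1-en-2-yl]-10-(TES-oxy)cyclodec-4-en-1-one
Product: 36 C8 3-methylbutanoate of 35 (3R,4Z,6R,7R,8R,10R)
Conditions: (i-BuCO)2O, DMAP, Et3N, CH2Cl2, 0 °C
Reagents that add atoms: 3-methylbutanoic anhydride, CC(C)CC(=O)OC(=O)CC(C)C
Why: DMAP-catalysed acyl transfer to the only free hydroxyl installs the isovalerate; any transannular O8/C1 hemiketal is in equilibrium with the open hydroxy ketone and is drained by acylation, and the low temperature avoids β-elimination of the C3 ether.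

Step 22
Reactants: 36 C8 3-methylbutanoate of 35 (3R,4Z,6R,7R,8R,10R)
Product: 37 (3R,4Z,6R,7S,8R,10R)-6,10-dihydroxy-7-(3-hydroxyprop-1-en-2-yl)-4,10-dimethyl-1-oxo-3-(PMB-oxy)cyclodec-4-en-8-yl 3-methylbutanoate (same configuration as 36; the C7 descriptor changes by ranking only)
Conditions: HF·pyridine (excess), THF, 0 °C → rt
Reagents that add atoms: none
Why: Excess HF·pyridine removes the remaining silyl ethers (O6 and O12 TBS, tertiary O10 TES) in an acidic, non-nucleophilic medium that should avoid acyl migration and elimination.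

Step 23
Reactants: 37 (3R,4Z,6R,7S,8R,10R)-6,10-dihydroxy-7-(3-hydroxyprop-1-en-2-yl)-4,10-dimethyl-1-oxo-3-(PMB-oxy)cyclodec-4-en-8-yl 3-methylbutanoate
Product: 40 3-O-PMB ether of 41 (3R,4Z,6R,7R,8R,10R), via hydroxy enal 38 (not isolated), via lactol 39 (not isolated)
Conditions: TEMPO (20 mol %), PhI(OAc)2, CH2Cl2, rt
Reagents that add atoms: none
Why: Nitroxyl-catalysed oxidation takes the primary allylic alcohol selectively to the enal, which is trapped by the C6 hydroxyl as the five-membered lactol and oxidized again to the α-methylene-γ-butyrolactone; secondary and tertiary hydroxyls react much more slowly, and the existing C6/C7 centres fix the trans ring fusion.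

Step 24
Reactants: 40 3-O-PMB ether of 41
Product: 41 (3R,4Z,6R,7R,8R,10R)-3,10-dihydroxy-1-oxogermacra-4,11(13)-dien-12,6-olide 8-(3-methylbutanoate)
Conditions: DDQ, CH2Cl2/pH 7 buffer, 0 °C
Reagents that add atoms: none
Why: Oxidative cleavage of the allylic PMB ether by DDQ under buffered conditions releases the C3 hydroxyl of the β-hydroxy ketone without acid or base that could trigger dehydration.

Compound list
1 | (R)-citramalic acid | OC(=O)[C@](C)(O)CC(=O)O | starting material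
2 | 2-[(4R)-2,2,4-trimethyl-5-oxo-1,3-dioxolan-4-yl]acetic acid | CC1(C)OC(=O)[C@@](C)(CC(=O)O)O1 | intermediate
3 | ethyl 2-(bromomethyl)acrylate | C=C(CBr)C(=O)OCC | starting material
4 | 2-(bromomethyl)prop-2-en-1-ol | C=C(CBr)CO | intermediate
5 | {[2-(bromomethyl)prop-2-en-1-yl]oxy}(tert-butyl)dimethylsilane | C=C(CBr)CO[Si](C)(C)C(C)(C)C | intermediate
6 | 2-[(4R)-2,2,4-trimethyl-5-oxo-1,3-dioxolan-4-yl]acetyl chloride | CC1(C)OC(=O)[C@@](C)(CC(=O)Cl)O1 | intermediate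
7 | {2-[(TBS-oxy)methyl]prop-2-en-1-yl}zinc bromide | C=C(C[Zn]Br)CO[Si](C)(C)C(C)(C)C | intermediate
8 | (5R)-5-{2-oxo-4-[(TBS-oxy)methyl]pent-4-en-1-yl}-2,2,5-trimethyl-1,3-dioxolan-4-one (C8 ketone) | CC1(C)OC(=O)[C@@](C)(CC(=O)CC(=C)CO[Si](C)(C)C(C)(C)C)O1 | intermediate
9 | 4-methoxybenzyl alcohol | COc1ccc(CO)cc1 | starting material
10 | allyl 4-methoxybenzyl ether | C=CCOCc1ccc(OC)cc1 | intermediate
11 | 2-[(4-methoxybenzyl)oxy]acetaldehyde | O=CCOCc1ccc(OC)cc1 | intermediate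
12 | (Z)-enol diisopinocampheylborinate of 8 (C7=C8, boron on O8) | CC1(C)OC(=O)[C@@](C)(C/C(=C/C(=C)CO[Si](C)(C)C(C)(C)C)OB([C@@H]2C[C@@H]3C[C@H]([C@H]2C)C3(C)C)[C@@H]2C[C@@H]3C[C@H]([C@H]2C)C3(C)C)O1 | intermediate
13 | (5R)-5-[(3S,4S)-4-hydroxy-5-(PMB-oxy)-2-oxo-3-[3-(TBS-oxy)prop-1-en-2-yl]pentyl]-2,2,5-trimethyl-1,3-dioxolan-4-one (6S,7S syn aldol) | CC1(C)OC(=O)[C@@](C)(CC(=O)[C@@H](C(=C)CO[Si](C)(C)C(C)(C)C)[C@H](O)COCc2ccc(OC)cc2)O1 | intermediate
14 | (5R)-5-[(2R,3R,4S)-2,4-dihydroxy-5-(PMB-oxy)-3-[3-(TBS-oxy)prop-1-en-2-yl]pentyl]-2,2,5-trimethyl-1,3-dioxolan-4-one (6,8-anti diol) | CC1(C)OC(=O)[C@@](C)(C[C@@H](O)[C@@H](C(=C)CO[Si](C)(C)C(C)(C)C)[C@H](O)COCc2ccc(OC)cc2)O1 | intermediate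
15 | (3R,5R)-3-hydroxy-5-[(2S,3S)-2-hydroxy-4-methylidene-1-(PMB-oxy)-5-(TBS-oxy)pentan-3-yl]-3-methyloxolan-2-one (O8→C1 lactone) | O=C1O[C@@H]([C@@H](C(=C)CO[Si](C)(C)C(C)(C)C)[C@H](O)COCc2ccc(OC)cc2)C[C@@]1(C)O | intermediate
16 | (3R,5R)-3-hydroxy-3-methyl-5-[(2S,3R)-4-methylidene-1-(PMB-oxy)-2,5-bis(TBS-oxy)pentan-3-yl]oxolan-2-one | O=C1O[C@@H]([C@@H](C(=C)CO[Si](C)(C)C(C)(C)C)[C@H](O[Si](C)(C)C(C)(C)C)COCc2ccc(OC)cc2)C[C@@]1(C)O | intermediate
17 | lithium (2R,4R,5R,6S)-2,4-dihydroxy-2-methyl-7-(PMB-oxy)-6-(TBS-oxy)-5-[3-(TBS-oxy)prop-1-en-2-yl]heptanoate | [Li+].[O-]C(=O)[C@](C)(O)C[C@@H](O)[C@@H](C(=C)CO[Si](C)(C)C(C)(C)C)[C@H](O[Si](C)(C)C(C)(C)C)COCc1ccc(OC)cc1 | intermediate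
18 | triethylsilyl (2R,4R,5R,6S)-2-methyl-7-(PMB-oxy)-6-(TBS-oxy)-5-[3-(TBS-oxy)prop-1-en-2-yl]-2,4-bis(TES-oxy)heptanoate | CC[Si](CC)(CC)OC(=O)[C@](C)(O[Si](CC)(CC)CC)C[C@@H](O[Si](CC)(CC)CC)[C@@H](C(=C)CO[Si](C)(C)C(C)(C)C)[C@H](O[Si](C)(C)C(C)(C)C)COCc1ccc(OC)cc1 | intermediate
19 | (2R,4R,5R,6S)-2-methyl-7-(PMB-oxy)-6-(TBS-oxy)-5-[3-(TBS-oxy)prop-1-en-2-yl]-2,4-bis(TES-oxy)heptanoic acid | OC(=O)[C@](C)(O[Si](CC)(CC)CC)C[C@@H](O[Si](CC)(CC)CC)[C@@H](C(=C)CO[Si](C)(C)C(C)(C)C)[C@H](O[Si](C)(C)C(C)(C)C)COCc1ccc(OC)cc1 | intermediate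
20 | prop-2-en-1-yl (2R,4R,5R,6S)-2-methyl-7-(PMB-oxy)-6-(TBS-oxy)-5-[3-(TBS-oxy)prop-1-en-2-yl]-2,4-bis(TES-oxy)heptanoate | C=CCOC(=O)[C@](C)(O[Si](CC)(CC)CC)C[C@@H](O[Si](CC)(CC)CC)[C@@H](C(=C)CO[Si](C)(C)C(C)(C)C)[C@H](O[Si](C)(C)C(C)(C)C)COCc1ccc(OC)cc1 | intermediate
21 | prop-2-en-1-yl (2R,4R,5R,6S)-7-hydroxy-2-methyl-6-(TBS-oxy)-5-[3-(TBS-oxy)prop-1-en-2-yl]-2,4-bis(TES-oxy)heptanoate | C=CCOC(=O)[C@](C)(O[Si](CC)(CC)CC)C[C@@H](O[Si](CC)(CC)CC)[C@@H](C(=C)CO[Si](C)(C)C(C)(C)C)[C@H](O[Si](C)(C)C(C)(C)C)CO | intermediate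
22 | prop-2-en-1-yl (2R,4R,5R,6S)-2-methyl-7-oxo-6-(TBS-oxy)-5-[3-(TBS-oxy)prop-1-en-2-yl]-2,4-bis(TES-oxy)heptanoate (C5 aldehyde) | C=CCOC(=O)[C@](C)(O[Si](CC)(CC)CC)C[C@@H](O[Si](CC)(CC)CC)[C@@H](C(=C)CO[Si](C)(C)C(C)(C)C)[C@H](O[Si](C)(C)C(C)(C)C)C=O | intermediate
23 | trichloroethylene | ClC=C(Cl)Cl | starting material
24 | 1-({[(E)-1,2-dichloroethenyl]oxy}methyl)-4-methoxybenzene | COc1ccc(CO/C(Cl)=C\Cl)cc1 | intermediate
25 | lithium 2-[(4-methoxybenzyl)oxy]ethynide | [Li]C#COCc1ccc(OC)cc1 | intermediate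
26 | 1-methoxy-4-[(prop-1-yn-1-yloxy)methyl]benzene | CC#COCc1ccc(OC)cc1 | intermediate
27 | chloro[(E)-1-(PMB-oxy)prop-1-en-2-yl]zirconocene | COc1ccc(CO/C=C(\C)[Zr](Cl)(C2C=CC=C2)C2C=CC=C2)cc1 | intermediate
28 | methyl[(E)-1-(PMB-oxy)prop-1-en-2-yl]zinc | COc1ccc(CO/C=C(\C)[Zn]C)cc1 | intermediate
29 | prop-2-en-1-yl (2R,4R,5R,6S,7R,8E)-7-hydroxy-2,8-dimethyl-9-(PMB-oxy)-6-(TBS-oxy)-5-[3-(TBS-oxy)prop-1-en-2-yl]-2,4-bis(TES-oxy)non-8-enoate | C=CCOC(=O)[C@](C)(O[Si](CC)(CC)CC)C[C@@H](O[Si](CC)(CC)CC)[C@@H](C(=C)CO[Si](C)(C)C(C)(C)C)[C@H](O[Si](C)(C)C(C)(C)C)[C@H](O)/C(C)=C/OCc1ccc(OC)cc1 | intermediate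
30 | (2R,4R,5R,6S,7R,8E)-7-hydroxy-2,8-dimethyl-9-(PMB-oxy)-6-(TBS-oxy)-5-[3-(TBS-oxy)prop-1-en-2-yl]-2,4-bis(TES-oxy)non-8-enoic acid (seco acid) | OC(=O)[C@](C)(O[Si](CC)(CC)CC)C[C@@H](O[Si](CC)(CC)CC)[C@@H](C(=C)CO[Si](C)(C)C(C)(C)C)[C@H](O[Si](C)(C)C(C)(C)C)[C@H](O)/C(C)=C/OCc1ccc(OC)cc1 | intermediate
31 | mixed anhydride of 30 and 2-methyl-6-nitrobenzoic acid | Cc1cccc([N+](=O)[O-])c1C(=O)OC(=O)[C@](C)(O[Si](CC)(CC)CC)C[C@@H](O[Si](CC)(CC)CC)[C@@H](C(=C)CO[Si](C)(C)C(C)(C)C)[C@H](O[Si](C)(C)C(C)(C)C)[C@H](O)/C(C)=C/OCc1ccc(OC)cc1 | intermediate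
32 | (3R,5R,6R,7S,8R)-3-methyl-8-[(1E)-1-(PMB-oxy)prop-1-en-2-yl]-7-(TBS-oxy)-6-[3-(TBS-oxy)prop-1-en-2-yl]-3,5-bis(TES-oxy)oxocan-2-one | O=C1O[C@H](/C(C)=C/OCc2ccc(OC)cc2)[C@@H](O[Si](C)(C)C(C)(C)C)[C@H](C(=C)CO[Si](C)(C)C(C)(C)C)[C@H](O[Si](CC)(CC)CC)C[C@@]1(C)O[Si](CC)(CC)CC | intermediate
33 | (3R,5R,6R,7S,8R)-3-methyl-2-methylidene-8-[(1E)-1-(PMB-oxy)prop-1-en-2-yl]-7-(TBS-oxy)-6-[3-(TBS-oxy)prop-1-en-2-yl]-3,5-bis(TES-oxy)oxocane | C=C1O[C@H](/C(C)=C/OCc2ccc(OC)cc2)[C@@H](O[Si](C)(C)C(C)(C)C)[C@H](C(=C)CO[Si](C)(C)C(C)(C)C)[C@H](O[Si](CC)(CC)CC)C[C@@]1(C)O[Si](CC)(CC)CC | intermediate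
34 | (3R,4Z,6R,7R,8R,10R)-4,10-dimethyl-3-(PMB-oxy)-6-(TBS-oxy)-7-[3-(TBS-oxy)prop-1-en-2-yl]-8,10-bis(TES-oxy)cyclodec-4-en-1-one | CC(C)(C)[Si](C)(C)O[C@@H]1/C=C(/C)[C@H](OCc2ccc(OC)cc2)CC(=O)[C@](C)(O[Si](CC)(CC)CC)C[C@@H](O[Si](CC)(CC)CC)[C@H]1C(=C)CO[Si](C)(C)C(C)(C)C | intermediate
35 | (3R,4Z,6R,7R,8R,10R)-8-hydroxy-4,10-dimethyl-3-(PMB-oxy)-6-(TBS-oxy)-7-[3-(TBS-oxy)prop-1-en-2-yl]-10-(TES-oxy)cyclodec-4-en-1-one | CC(C)(C)[Si](C)(C)O[C@@H]1/C=C(/C)[C@H](OCc2ccc(OC)cc2)CC(=O)[C@](C)(O[Si](CC)(CC)CC)C[C@@H](O)[C@H]1C(=C)CO[Si](C)(C)C(C)(C)C | intermediate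
36 | C8 3-methylbutanoate of 35 (3R,4Z,6R,7R,8R,10R) | CC(C)(C)[Si](C)(C)O[C@@H]1/C=C(/C)[C@H](OCc2ccc(OC)cc2)CC(=O)[C@](C)(O[Si](CC)(CC)CC)C[C@@H](OC(=O)CC(C)C)[C@H]1C(=C)CO[Si](C)(C)C(C)(C)C | intermediate
37 | (3R,4Z,6R,7S,8R,10R)-6,10-dihydroxy-7-(3-hydroxyprop-1-en-2-yl)-4,10-dimethyl-1-oxo-3-(PMB-oxy)cyclodec-4-en-8-yl 3-methylbutanoate | O[C@@H]1/C=C(/C)[C@H](OCc2ccc(OC)cc2)CC(=O)[C@](C)(O)C[C@@H](OC(=O)CC(C)C)[C@H]1C(=C)CO | intermediate
38 | C12 aldehyde of 37 (2-substituted acrylaldehyde; 3R,4Z,6R,7S,8R,10R) | O[C@@H]1/C=C(/C)[C@H](OCc2ccc(OC)cc2)CC(=O)[C@](C)(O)C[C@@H](OC(=O)CC(C)C)[C@H]1C(=C)C=O | intermediate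
39 | 6,12-lactol of 38 (both C12 epimers) | C=C1C(O)O[C@@H]2/C=C(/C)[C@H](OCc3ccc(OC)cc3)CC(=O)[C@](C)(O)C[C@@H](OC(=O)CC(C)C)[C@@H]12 | intermediate
40 | 3-O-(4-methoxybenzyl) ether of 41 (3R,4Z,6R,7R,8R,10R) | C=C1C(=O)O[C@@H]2/C=C(/C)[C@H](OCc3ccc(OC)cc3)CC(=O)[C@](C)(O)C[C@@H](OC(=O)CC(C)C)[C@@H]12 | intermediate
41 | (3R,4Z,6R,7R,8R,10R)-3,10-dihydroxy-1-oxogermacra-4,11(13)-dien-12,6-olide 8-(3-methylbutanoate), CNP0406522.1 | C=C1C(=O)O[C@@H]2/C=C(/C)[C@H](O)CC(=O)[C@](C)(O)C[C@@H](OC(=O)CC(C)C)[C@@H]12 | target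

Total step count: 24. Longest linear sequence: 20 steps (3 → 4 → 5 → 8 → 13 → 15 → 16 → 19 → 20 → 21 → 22 → 29 → 30 → 32 → 33 → 34 → 35 → 36 → 37 → 40 → 41).

Steps most likely to fail

Step 19 (ring expansion). What may go wrong: the shift may be slow at temperatures that the two enol ethers survive, so that prolonged heating brings in heterolysis of the C5–O bond or a follow-up Cope shift of the C4=C5/C11=C13 diene of 34. Fallback: the ring expansion is taken out of the thermal regime. Setting out from 33, triisobutylaluminium (i-Bu3Al, CH2Cl2, −78 °C → rt) binds the ring oxygen, should trigger the same C2–C3 bond formation at low temperature and reduces the new ketone by β-hydride transfer, giving the cyclodec-4-en-1-ol F1 as a mixture of C1 epimers. Dess–Martin oxidation of F1 (NaHCO3, CH2Cl2) comes back to the route at 34.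

Step 15 (alkenyl addition). What may go wrong: zinc chelation between the aldehyde oxygen and O6 may compete with the Felkin–Anh mode and erode or invert facial selectivity at C5, and β-elimination of the alkenyl metal drains the reagent. Fallback: C5 is set by reduction instead of addition. Setting out from 22, the addition is run as before and the crude mixture of C5 epimers is oxidized with MnO2 (CH2Cl2) to the vinylogous ester ketone F2. Reagent-controlled reduction with (R)-2-methyl-CBS-oxazaborolidine and catecholborane (toluene, −78 °C, alkenyl group as the large substituent) should then come back at 29.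

Step 7 (aldol). What may go wrong: weak facial discrimination by the isopinocampheyl ligands on this cross-conjugated enolate (C10 is too remote to help), or partial enolization toward C9. Fallback: control is moved from the enolate to a chiral Lewis acid on the aldehyde. Setting out from 8, TMSOTf and Et3N (CH2Cl2, 0 °C) give the conjugated silyl dienol ether F3. A Mukaiyama aldol addition of F3 to 11 catalysed by [Cu((S,S)-Ph-pybox)](SbF6)2 (CH2Cl2, −78 °C, two-point binding of the α-alkoxy aldehyde, ligand enantiomer chosen for the 6S,7S sense) should give the O6 trimethylsilyl ether F4. Dilute HCl in THF/H2O removes the trimethylsilyl group and comes back at 13.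

Further compounds
F1 | step 19 | (3R,4Z,6R,7R,8R,10R)-4,10-dimethyl-3-(PMB-oxy)-6-(TBS-oxy)-7-[3-(TBS-oxy)prop-1-en-2-yl]-8,10-bis(TES-oxy)cyclodec-4-en-1-ol (C1 epimers) | CC(C)(C)[Si](C)(C)O[C@@H]1/C=C(/C)[C@H](OCc2ccc(OC)cc2)CC(O)[C@](C)(O[Si](CC)(CC)CC)C[C@@H](O[Si](CC)(CC)CC)[C@H]1C(=C)CO[Si](C)(C)C(C)(C)C
F2 | step 15 | prop-2-en-1-yl (2R,4R,5R,6S,8E)-2,8-dimethyl-7-oxo-9-(PMB-oxy)-6-(TBS-oxy)-5-[3-(TBS-oxy)prop-1-en-2-yl]-2,4-bis(TES-oxy)non-8-enoate | C=CCOC(=O)[C@](C)(O[Si](CC)(CC)CC)C[C@@H](O[Si](CC)(CC)CC)[C@@H](C(=C)CO[Si](C)(C)C(C)(C)C)[C@H](O[Si](C)(C)C(C)(C)C)C(=O)/C(C)=C/OCc1ccc(OC)cc1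
F3 | step 7 | (Z)-trimethylsilyl dienol ether of 8 (C7=C8, silicon on O8) | CC1(C)OC(=O)[C@@](C)(C/C(O[Si](C)(C)C)=C/C(=C)CO[Si](C)(C)C(C)(C)C)O1
F4 | step 7 | O6-trimethylsilyl ether of 13 | CC1(C)OC(=O)[C@@](C)(CC(=O)[C@@H](C(=C)CO[Si](C)(C)C(C)(C)C)[C@H](O[Si](C)(C)C)COCc2ccc(OC)cc2)O1
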